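**Strategy.** The route rests on cutting the C4–C5 bond of 1-(4-hydroxy-3-methoxyphenyl)hexadecane-3,5-dione, the bond between the central methylene and the carbonyl carbon that carries the undecyl chain. One operation, a protecting-group-free crossed Claisen C-acylation, joins commercial zingerone (C11) to dodecanoyl chloride (C12) and completes the whole skeleton. The step exploits the C3/C4/C5 1,3-diketone: C4 is the methyl carbon of zingerone, its kinetically most accessible α-position, and the acidity of the C4–H between two carbonyls turns the product at once into a chelated lithium diketonate that resists a second acylation. The phenol of the guaiacol ring travels as its lithium phenoxide. The precursor is the dilithium dianion of zingerone.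

Key step: step 1

Assumption: 5 is drawn as the diketo tautomer, which in solution should stand in equilibrium with its chelated enol; zingerone and dodecanoyl chloride are taken as purchased.

**Step 1**
Reactants: 1 zingerone (2.0 equiv); 2 dodecanoyl chloride (1.0 equiv)
Product: 5 [12]-gingerdione (1-(4-hydroxy-3-methoxyphenyl)hexadecane-3,5-dione), via zingerone dilithium dianion 3 (not isolated), via dilithium phenoxide diketonate 4 (not isolated)
Conditions: LiN(SiMe3)2 (4.1 equiv), THF, −78 °C, 1 h; then 2 (1.0 equiv, slow addition), −78 → 0 °C; 1 M HCl
Reagents that add atoms: none
Why: Crossed Claisen condensation in the form of a C-acylation of a lithium enolate by an acid chloride: LiN(SiMe3)2 first turns the phenol of 1 into its lithium phenoxide and then removes a proton from the methyl group (C1 of the butanone, the less hindered α-position under kinetic control at −78 °C) and not from the C3 methylene, and the enolate carbon of dianion 3 adds to the carbonyl of 2 and expels chloride, which forms the C4–C5 bond of the hexadecane-3,5-dione. The closest known reaction types are the one-pot preparation of 1,3-diketones from lithium enolates and acid chlorides and the regioselective aldol addition of this same dianion to aldehydes at its methyl terminus. No ring is closed and no stereocenter is formed. Three selectivities are needed: methyl over methylene enolisation, secured by the bulky amide base at low temperature; carbon over oxygen acylation, secured because the enolate carbon is the strongest nucleophile present, because 2 is added slowly to an excess of 3, and because any aryl or enol dodecanoate formed at a phenoxide or enolate oxygen is an active ester that should pass its acyl group on to remaining enolate on warming; and single over double acylation, secured because the new diketone is deprotonated at once at C4 by a second molecule of 3 to give the chelated diketonate 4, a poor nucleophile. Acidic work-up should protonate 4 to 5 and return the second equivalent of 1, which served as proton acceptor, for recovery.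

**Compound list**
1 | zingerone, 4-(4-hydroxy-3-methoxyphenyl)butan-2-one | CC(=O)CCc1ccc(O)c(OC)c1 | starting material
2 | dodecanoyl chloride (lauroyl chloride) | CCCCCCCCCCCC(=O)Cl | starting material
3 | dilithium dianion of zingerone (lithium phenoxide plus terminal lithium enolate) | [Li+].[Li+].C=C([O-])CCc1ccc([O-])c(OC)c1 | intermediate
4 | dilithium salt of 5 (lithium phenoxide plus chelated Z lithium 1,3-diketonate) | [Li+].[Li+].CCCCCCCCCCC/C([O-])=C/C(=O)CCc1ccc([O-])c(OC)c1 | intermediate
5 | [12]-gingerdione, 1-(4-hydroxy-3-methoxyphenyl)hexadecane-3,5-dione | CCCCCCCCCCCC(=O)CC(=O)CCc1ccc(O)c(OC)c1 | target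

**Total step count:** 1
**Longest linear sequence:** 1 step

**Steps most likely to fail** (the route has one step, so the list has one entry)

1. Step 1. Three processes may go wrong:
- Acylation may go to a phenoxide or enolate oxygen and the acyl group may not be passed on to carbon.
- Proton exchange between enolate and free ketone on warming may move the enolate to the C3 methylene.
- The acid chloride may be lost through ketene formation.

Fallback (sets out from 1, comes back at 5): the same C4–C5 bond would be made at the alcohol oxidation level with the phenol masked. Zingerone 1 would be silylated (t-BuMe2SiCl, imidazole, DMF, rt) to 4-[4-(tert-butyldimethylsilyloxy)-3-methoxyphenyl]butan-2-one F1. Kinetic deprotonation (LiN(i-Pr)2, THF, −78 °C) should give the terminal lithium enolate of the silyl ether F2. Aldol addition of this enolate to dodecanal (CCCCCCCCCCCC=O) at −78 °C should give racemic 1-[4-(tert-butyldimethylsilyloxy)-3-methoxyphenyl]-5-hydroxyhexadecan-3-one F3. Oxidation of the β-hydroxy ketone with 2-iodoxybenzoic acid (EtOAc, 75 °C) should give 1-[4-(tert-butyldimethylsilyloxy)-3-methoxyphenyl]hexadecane-3,5-dione F4, which removes the carbinol stereocenter. Buffered desilylation (Bu4NF, AcOH, THF, 0 °C) would then return to 5.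

**Further compounds**
F1 | step 1 | 4-[4-(tert-butyldimethylsilyloxy)-3-methoxyphenyl]butan-2-one | CC(=O)CCc1ccc(O[Si](C)(C)C(C)(C)C)c(OC)c1
F2 | step 1 | terminal lithium enolate of the silyl ether F1 | [Li+].C=C([O-])CCc1ccc(O[Si](C)(C)C(C)(C)C)c(OC)c1
F3 | step 1 | racemic 1-[4-(tert-butyldimethylsilyloxy)-3-methoxyphenyl]-5-hydroxyhexadecan-3-one | CCCCCCCCCCCC(O)CC(=O)CCc1ccc(O[Si](C)(C)C(C)(C)C)c(OC)c1
F4 | step 1 | 1-[4-(tert-butyldimethylsilyloxy)-3-methoxyphenyl]hexadecane-3,5-dione | CCCCCCCCCCCC(=O)CC(=O)CCc1ccc(O[Si](C)(C)C(C)(C)C)c(OC)c1
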